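**Retrosynthetic overview**
- Endgame: the target comes from one acidolysis (acetonide and tert-butyl ester) of the C2 ester made by Steglich acylation of the acetonide-protected macrolactone with mono-tert-butyl (E,E)-muconate (one Wittig step).
- Macrolactone: the ten-membered ring is closed at C6–C7 by an intramolecular nickel/photoredox decarboxylative alkenylation. A C7 radical, made from a C7 carboxylic acid, couples with the tethered (E)-C5=C6 alkenyl iodide, so ring closure and the C7 stereocentre come from one operation on an acyclic seco acid.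
- Enabling feature: the C7/C8 vicinal diol next to C6. Tied up as a 2,2-dimethyl-1,3-dioxolane (ring O7–C7–C8–O8–CMe2, absent from the target), O7 stabilises the C7 radical and the ring forces the new C6–C7 bond trans to the C8 substituent, whatever the C7 configuration of the precursor (stereoconvergent). The (E)-C5=C6 alkene maps onto an (E)-alkenyl iodide.
- Seco acid: C1–O9 ester of (2S,5E)-6-iodo-2-silyloxyhex-5-enoic acid (from L-homopropargylglycine) with the C7–C12 alcohol from 2,3-O-isopropylidene-D-ribonolactone. C8 and C9 come from the chiral pool, C7 is deliberately left "wrong", and the old lactone carbon leaves as CO2.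
- Ring order: dioxolane (present in the starting material), then the ten-membered lactone (key step), then the dioxolane is cleaved last.

Key step: step 11

Remark: locants C1–C12 are those of the target lactone (C1 lactone carbonyl, C9/O9 the propyl-bearing carbon and ring oxygen, C10–C12 propyl); in the heptitol names C1 is the former lactone carbon and C2, C3, C4 are target C7, C8, C9; L-homopropargylglycine and (E)-4-oxobut-2-enoic acid are taken as catalogue chemicals.

Step 1
Reactants: 1 2,3-O-isopropylidene-D-ribono-1,4-lactone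
Product: 2 2,3-O-isopropylidene-5-O-(trifluoromethylsulfonyl)-D-ribono-1,4-lactone
Conditions: Tf2O, pyridine, CH2Cl2, −20 °C
Reagents that add atoms: trifluoromethanesulfonic anhydride, O=S(=O)(OS(=O)(=O)C(F)(F)F)C(F)(F)F
Why: O-sulfonylation of the only free (primary) hydroxyl gives a triflate leaving group without touching a stereocentre.

Step 2
Reactants: 2 2,3-O-isopropylidene-5-O-(trifluoromethylsulfonyl)-D-ribono-1,4-lactone
Product: 3 5,6,7-trideoxy-2,3-O-isopropylidene-D-ribo-heptono-1,4-lactone (the propyl lactone)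
Conditions: EtMgBr, CuBr·SMe2 (10 mol%), THF, −78 to −30 °C
Reagents that add atoms: ethylmagnesium bromide, CC[Mg]Br
Why: Copper-catalysed sp3–sp3 coupling of a primary alkyl triflate with a Grignard reagent should outrun addition to the lactone at low temperature and completes the propyl group (C10–C12) without touching C8 or C9.

Step 3
Reactants: 3 5,6,7-trideoxy-2,3-O-isopropylidene-D-ribo-heptono-1,4-lactone
Product: 4 5,6,7-trideoxy-2,3-O-isopropylidene-D-ribo-heptitol
Conditions: LiBH4, THF, 0 °C to rt; aq. NH4Cl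
Reagents that add atoms: none
Why: Borohydride reduction of the gamma-lactone to the 1,4-diol frees the C9 hydroxyl and leaves the former carbonyl carbon as a CH2OH handle on C7, with no stereocentre touched.

Step 4
Reactants: 4 5,6,7-trideoxy-2,3-O-isopropylidene-D-ribo-heptitol
Product: 5 1-O-(tert-butyldimethylsilyl)-5,6,7-trideoxy-2,3-O-isopropylidene-D-ribo-heptitol
Conditions: TBSCl (1.05 equiv), imidazole, CH2Cl2, 0 °C
Reagents that add atoms: tert-butyldimethylsilyl chloride, CC(C)(C)[Si](C)(C)Cl
Why: Sterically controlled silyl ether formation at the primary hydroxyl leaves the hindered secondary C9 hydroxyl free.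

Step 5
Reactants: 6 L-homopropargylglycine, (S)-2-aminohex-5-ynoic acid
Product: 7 (S)-2-hydroxyhex-5-ynoic acid
Conditions: NaNO2, 1 M H2SO4, H2O, 0 °C to rt
Reagents that add atoms: water, O
Why: Diazotisation of the alpha-amino acid with hydrolysis through the alpha-lactone (double inversion, net retention) carries the L configuration over to (S)-C2.

Step 6
Reactants: 7 (S)-2-hydroxyhex-5-ynoic acid
Product: 9 (S)-2-(tert-butyldiphenylsilyloxy)hex-5-ynoic acid, via silyl ester 8 (not isolated)
Conditions: TBDPSCl (2.3 equiv), imidazole, DMF, rt; then K2CO3, MeOH/THF/H2O, rt; 1 M HCl to pH 3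
Reagents that add atoms: tert-butyldiphenylsilyl chloride, CC(C)(C)[Si](Cl)(c1ccccc1)c1ccccc1
Why: Exhaustive silylation followed by selective hydrolysis of the labile silyl ester leaves only the robust silyl ether on O2 and does not affect C2.

Step 7
Reactants: 9 (S)-2-(tert-butyldiphenylsilyloxy)hex-5-ynoic acid
Product: 11 (2S,5E)-2-(tert-butyldiphenylsilyloxy)-6-iodohex-5-enoic acid, via alkenylzirconocene 10 (not isolated)
Conditions: Cp2Zr(H)Cl (2.5 equiv), THF, rt; then I2, 0 °C; aq. HCl/Na2S2O3
Reagents that add atoms: iodine, II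
Why: Hydrozirconation with the Schwartz reagent (syn addition, zirconium at the terminal carbon, the first equivalent being consumed by the acid as its zirconium carboxylate) and iodinolysis with retention should give only the (E)-alkenyl iodide.

Step 8
Reactants: 5 1-O-(tert-butyldimethylsilyl)-5,6,7-trideoxy-2,3-O-isopropylidene-D-ribo-heptitol; 11 (2S,5E)-2-(tert-butyldiphenylsilyloxy)-6-iodohex-5-enoic acid
Product: 12 1-O-(tert-butyldimethylsilyl)-4-O-[(2S,5E)-2-(tert-butyldiphenylsilyloxy)-6-iodohex-5-enoyl]-5,6,7-trideoxy-2,3-O-isopropylidene-D-ribo-heptitol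
Conditions: EDC·HCl, DMAP, CH2Cl2, 0 °C to rt
Reagents that add atoms: none
Why: Steglich esterification of the hindered secondary alcohol forms the C1–O9 ester that later tethers the two reacting ends, with no change at any stereocentre.

Step 9
Reactants: 12 the bis-silylated ester
Product: 13 4-O-[(2S,5E)-2-(tert-butyldiphenylsilyloxy)-6-iodohex-5-enoyl]-5,6,7-trideoxy-2,3-O-isopropylidene-D-ribo-heptitol
Conditions: HF·pyridine, pyridine, THF, 0 °C
Reagents that add atoms: none
Why: Fluoride-mediated desilylation removes the primary TBS ether selectively over the bulky secondary TBDPS ether, and the buffered reagent spares the acetonide.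

Step 10
Reactants: 13 the primary alcohol
Product: 15 4-O-[(2S,5E)-2-(tert-butyldiphenylsilyloxy)-6-iodohex-5-enoyl]-5,6,7-trideoxy-2,3-O-isopropylidene-D-ribo-heptonic acid, via aldehyde 14 (not isolated)
Conditions: TEMPO (20 mol%), PhI(OAc)2 (2.5 equiv), MeCN/H2O 1:1, rt
Reagents that add atoms: water, O
Why: Oxoammonium oxidation (TEMPO with a hypervalent iodine co-oxidant) takes the primary alcohol through the aldehyde hydrate to the acid, and any epimerisation at C7 on the way is harmless because that centre is erased in the next step.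

Step 11
Reactants: 15 the seco acid (cis-dioxolane, D-ribo)
Product: 17 (2S,5E,7R,8R,9R)-2-(tert-butyldiphenylsilyloxy)-7,8-(isopropylidenedioxy)-9-propylnon-5-en-9-olide (trans-fused dioxolane; same spatial arrangement as the target), via dioxolanyl radical 16 (not isolated)
Conditions: [Ir{dF(CF3)ppy}2(dtbbpy)]PF6 (2 mol%), NiCl2·glyme (20 mol%), 4,4'-di-tert-butyl-2,2'-bipyridine (25 mol%), DBU (1.5 equiv), degassed DMSO (1 mM, 15 added over 12 h), blue LEDs (450 nm), 25 °C
Reagents that add atoms: none
Why: Proposed new method: the excited iridium photocatalyst oxidises the carboxylate of 15, CO2 is lost and the alpha-oxy dioxolan-4-yl radical 16 results, while zerovalent nickel inserts into the tethered alkenyl C–I bond; capture of the radical at nickel and C(sp3)–C(sp2) reductive elimination from trivalent nickel form the C6–C7 bond, the closest known reaction type being the intermolecular nickel/photoredox decarboxylative alkenylation of alpha-oxy carboxylic acids (and of tartrate-acetonide acid derivatives, which couple trans) with alkenyl halides, not yet used to close a medium ring. The ten-membered lactone is closed by intramolecular cross-coupling at the metal (an eleven-membered nickelacycle that contracts on reductive elimination), not by radical addition to the alkene, so no exo/endo question arises. The new stereocentre C7 is controlled by the temporary dioxolane ring: the planar radical is bonded anti to the C8 side chain to give the trans-4,5-disubstituted dioxolane (7,8-threo) from either C7 epimer of 15, so the cis (ribo) acid converges on the required configuration. The (E) geometry of C5=C6 is carried over from the iodide because oxidative addition and reductive elimination retain alkene geometry. The step needs ring closure over oligomerisation, secured by about 1 mM concentration, slow substrate addition and the low stationary radical concentration, and C–C over C–O coupling, secured by the silyl group on O2 and the fast decarboxylation of the alpha-oxy carboxyl radical.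

Step 12
Reactants: 17 the silyl-protected macrolactone
Product: 18 (2S,5E,7R,8R,9R)-2-hydroxy-7,8-(isopropylidenedioxy)-9-propylnon-5-en-9-olide
Conditions: TBAF, AcOH (1:1), THF, 0 °C to rt
Reagents that add atoms: none
Why: Acetic acid-buffered fluoride desilylation removes the TBDPS ether without epimerising C2 or opening the lactone.

Step 13
Reactants: 19 (E)-4-oxobut-2-enoic acid; 20 tert-butyl (triphenylphosphoranylidene)acetate
Product: 21 (2E,4E)-6-tert-butoxy-6-oxohexa-2,4-dienoic acid (mono-tert-butyl E,E-muconate)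
Conditions: CH2Cl2, rt
Reagents that add atoms: none
Why: Wittig olefination with a stabilised ylide gives the new (E)-alkene and keeps the existing one, and in CH2Cl2 the carboxylic acid should not quench the ylide.

Step 14
Reactants: 18 the C2 alcohol; 21 mono-tert-butyl E,E-muconate
Product: 22 (2S,5E,7R,8R,9R)-2-[(2E,4E)-6-tert-butoxy-6-oxohexa-2,4-dienoyloxy]-7,8-(isopropylidenedioxy)-9-propylnon-5-en-9-olide
Conditions: EDC·HCl, DMAP, CH2Cl2, 0 °C to rt
Reagents that add atoms: none
Why: Steglich esterification acylates the only free hydroxyl (C2) because the 7,8-diol is masked in the dioxolane.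

Step 15
Reactants: 22 the fully protected ester
Product: 23 (2S,5E,7R,8S,9R)-2-[(2E,4E)-5-carboxypenta-2,4-dienoyloxy]-7,8-dihydroxy-9-propylnon-5-en-9-olide (CNP0476488.5)
Conditions: TFA/CH2Cl2/H2O 25:70:5, 0 °C to rt
Reagents that add atoms: none
Why: Acidolysis hydrolyses the isopropylidene acetal and cleaves the tert-butyl ester (loss of isobutene) in one operation and should leave the lactone, the dienoate and all four stereocentres unchanged.

**Compound list**
1 | 2,3-O-isopropylidene-D-ribono-1,4-lactone | CC1(C)O[C@@H]2[C@@H](CO)OC(=O)[C@@H]2O1 | starting material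
2 | 2,3-O-isopropylidene-5-O-(trifluoromethylsulfonyl)-D-ribono-1,4-lactone | CC1(C)O[C@@H]2[C@@H](COS(=O)(=O)C(F)(F)F)OC(=O)[C@@H]2O1 | intermediate
3 | 5,6,7-trideoxy-2,3-O-isopropylidene-D-ribo-heptono-1,4-lactone | CC1(C)O[C@@H]2[C@@H](CCC)OC(=O)[C@@H]2O1 | intermediate
4 | 5,6,7-trideoxy-2,3-O-isopropylidene-D-ribo-heptitol | CC1(C)O[C@H]([C@@H](CCC)O)[C@H](CO)O1 | intermediate
5 | 1-O-(tert-butyldimethylsilyl)-5,6,7-trideoxy-2,3-O-isopropylidene-D-ribo-heptitol | CC1(C)O[C@H]([C@@H](CCC)O)[C@H](CO[Si](C)(C)C(C)(C)C)O1 | intermediate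
6 | L-homopropargylglycine, (S)-2-aminohex-5-ynoic acid | N[C@@H](CCC#C)C(=O)O | starting material
7 | (S)-2-hydroxyhex-5-ynoic acid | O[C@@H](CCC#C)C(=O)O | intermediate
8 | tert-butyldiphenylsilyl (S)-2-(tert-butyldiphenylsilyloxy)hex-5-ynoate | C#CCC[C@H](O[Si](c1ccccc1)(c1ccccc1)C(C)(C)C)C(=O)O[Si](c1ccccc1)(c1ccccc1)C(C)(C)C | intermediate
9 | (S)-2-(tert-butyldiphenylsilyloxy)hex-5-ynoic acid | C#CCC[C@H](O[Si](c1ccccc1)(c1ccccc1)C(C)(C)C)C(=O)O | intermediate
10 | (E)-alkenylzirconocene chloride of 9 as its zirconocene chloride carboxylate (cyclopentadienyl ligands drawn sigma-bonded) | Cl[Zr](/C=C/CC[C@H](O[Si](c1ccccc1)(c1ccccc1)C(C)(C)C)C(=O)O[Zr](Cl)(C1C=CC=C1)C1C=CC=C1)(C1C=CC=C1)C1C=CC=C1 | intermediate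
11 | (2S,5E)-2-(tert-butyldiphenylsilyloxy)-6-iodohex-5-enoic acid | I/C=C/CC[C@H](O[Si](c1ccccc1)(c1ccccc1)C(C)(C)C)C(=O)O | intermediate
12 | 1-O-(tert-butyldimethylsilyl)-4-O-[(2S,5E)-2-(tert-butyldiphenylsilyloxy)-6-iodohex-5-enoyl]-5,6,7-trideoxy-2,3-O-isopropylidene-D-ribo-heptitol | CC1(C)O[C@H]([C@@H](CCC)OC(=O)[C@H](CC/C=C/I)O[Si](c2ccccc2)(c2ccccc2)C(C)(C)C)[C@H](CO[Si](C)(C)C(C)(C)C)O1 | intermediate
13 | 4-O-[(2S,5E)-2-(tert-butyldiphenylsilyloxy)-6-iodohex-5-enoyl]-5,6,7-trideoxy-2,3-O-isopropylidene-D-ribo-heptitol | CC1(C)O[C@H]([C@@H](CCC)OC(=O)[C@H](CC/C=C/I)O[Si](c2ccccc2)(c2ccccc2)C(C)(C)C)[C@H](CO)O1 | intermediate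
14 | 4-O-[(2S,5E)-2-(tert-butyldiphenylsilyloxy)-6-iodohex-5-enoyl]-5,6,7-trideoxy-2,3-O-isopropylidene-aldehydo-D-ribo-heptose | CC1(C)O[C@H]([C@@H](CCC)OC(=O)[C@H](CC/C=C/I)O[Si](c2ccccc2)(c2ccccc2)C(C)(C)C)[C@H](C=O)O1 | intermediate
15 | 4-O-[(2S,5E)-2-(tert-butyldiphenylsilyloxy)-6-iodohex-5-enoyl]-5,6,7-trideoxy-2,3-O-isopropylidene-D-ribo-heptonic acid | CC1(C)O[C@H]([C@@H](CCC)OC(=O)[C@H](CC/C=C/I)O[Si](c2ccccc2)(c2ccccc2)C(C)(C)C)[C@H](C(=O)O)O1 | intermediate
16 | 2,2-dimethyl-1,3-dioxolan-4-yl radical from 15 (C7 planar; C8, C9 and C2 as in 15) | CC1(C)O[C@H]([C@@H](CCC)OC(=O)[C@H](CC/C=C/I)O[Si](c2ccccc2)(c2ccccc2)C(C)(C)C)[CH]O1 | intermediate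
17 | (2S,5E,7R,8R,9R)-2-(tert-butyldiphenylsilyloxy)-7,8-(isopropylidenedioxy)-9-propylnon-5-en-9-olide | CCC[C@H]1OC(=O)[C@@H](O[Si](c2ccccc2)(c2ccccc2)C(C)(C)C)CC/C=C/[C@H]2OC(C)(C)O[C@H]12 | intermediate
18 | (2S,5E,7R,8R,9R)-2-hydroxy-7,8-(isopropylidenedioxy)-9-propylnon-5-en-9-olide | CCC[C@H]1OC(=O)[C@@H](O)CC/C=C/[C@H]2OC(C)(C)O[C@H]12 | intermediate
19 | (E)-4-oxobut-2-enoic acid | O=C/C=C/C(=O)O | starting material
20 | tert-butyl (triphenylphosphoranylidene)acetate | CC(C)(C)OC(=O)C=P(c1ccccc1)(c1ccccc1)c1ccccc1 | starting material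
21 | (2E,4E)-6-tert-butoxy-6-oxohexa-2,4-dienoic acid | OC(=O)/C=C/C=C/C(=O)OC(C)(C)C | intermediate
22 | (2S,5E,7R,8R,9R)-2-[(2E,4E)-6-tert-butoxy-6-oxohexa-2,4-dienoyloxy]-7,8-(isopropylidenedioxy)-9-propylnon-5-en-9-olide | CCC[C@H]1OC(=O)[C@@H](OC(=O)/C=C/C=C/C(=O)OC(C)(C)C)CC/C=C/[C@H]2OC(C)(C)O[C@H]12 | intermediate
23 | (2S,5E,7R,8S,9R)-2-[(2E,4E)-5-carboxypenta-2,4-dienoyloxy]-7,8-dihydroxy-9-propylnon-5-en-9-olide | CCC[C@H]1OC(=O)[C@@H](OC(=O)/C=C/C=C/C(=O)O)CC/C=C/[C@@H](O)[C@@H]1O | target

(The C8 descriptor is R in 17, 18 and 22 and S in 23 only because the CIP priorities change when O7 becomes a free hydroxyl; the spatial arrangement is the same.)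

**Totals**
Total step count: 15. Longest linear sequence: 11 steps (1, 2, 3, 4, 8, 9, 10, 11, 12, 14, 15).

**Steps most likely to fail**

Step 11 (proposed new method). Intermolecular coupling to oligomers, or hydrogen-atom quenching of the C7 radical (protodecarboxylation), may outrun ring closure at nickel. The fallback closes the same bond by a Nozaki–Hiyama–Kishi macrocyclisation and sets out from acid 11. (E)-Hex-2-en-1-ol is epoxidised by Sharpless asymmetric epoxidation (Ti(OiPr)4, L-(+)-diethyl tartrate, tBuOOH) to (2S,3S)-2,3-epoxyhexan-1-ol F1. Ti(OiPr)4-mediated opening of F1 at its C3 by acid 11, with inversion, installs the C1–O9 ester directly and gives (2S,3R)-1,2-dihydroxyhexan-3-yl (2S,5E)-2-(tert-butyldiphenylsilyloxy)-6-iodohex-5-enoate F2. TESOTf and 2,6-lutidine give the bis(triethylsilyl) ether F3. Swern oxidation, which cleaves and oxidises only the primary silyl ether, gives the C7 aldehyde F4. Ring closure with CrCl2 and catalytic NiCl2 in DMSO at high dilution, with a chiral sulfonamide ligand on chromium if substrate control favours the 7-epimer, gives the macrocyclic allylic alcohol F5. PPTS in MeOH removes the triethylsilyl group to give the diol F6, and 2,2-dimethoxypropane with PPTS closes the acetonide, returning to the route at 17.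

Step 2. Addition of the Grignard reagent to the lactone carbonyl, or elimination of the triflate, may compete with substitution. The fallback sets out from 1: Dess–Martin oxidation gives the 5-aldehyde 2,3-O-isopropylidene-D-ribo-pentodialdono-1,4-lactone F7, Wittig olefination with ethyltriphenylphosphonium bromide and KHMDS at −78 °C gives the (Z)-alkene 5,6,7-trideoxy-2,3-O-isopropylidene-D-ribo-hept-5-enono-1,4-lactone F8, and hydrogenation (H2, Pd/C, EtOAc) returns to the route at 3.

Step 7. The hydride may be consumed by the carboxylic acid so that hydrozirconation stays incomplete, or the zirconium carboxylate may be reduced. The fallback sets out from 9 and moves the iodide formation behind the esterification: 9 and alcohol 5 are joined (EDC·HCl, DMAP) to the alkyne ester F9, hydrozirconation (Cp2Zr(H)Cl, THF) gives the alkenylzirconocene F10, and iodine returns to the route at 12.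

Further compounds
F1 | step 11 | (2S,3S)-2,3-epoxyhexan-1-ol | OC[C@@H]1O[C@H]1CCC
F2 | step 11 | (2S,3R)-1,2-dihydroxyhexan-3-yl (2S,5E)-2-(tert-butyldiphenylsilyloxy)-6-iodohex-5-enoate | OC[C@H](O)[C@H](OC(=O)[C@H](CC/C=C/I)O[Si](c1ccccc1)(c1ccccc1)C(C)(C)C)CCC
F3 | step 11 | 1,2-bis(triethylsilyl) ether of F2 | CC[Si](CC)(CC)OC[C@H](O[Si](CC)(CC)CC)[C@H](OC(=O)[C@H](CC/C=C/I)O[Si](c1ccccc1)(c1ccccc1)C(C)(C)C)CCC
F4 | step 11 | C7 aldehyde, 1-oxo-2-(triethylsilyloxy)hexan-3-yl (2S,5E)-2-(tert-butyldiphenylsilyloxy)-6-iodohex-5-enoate (C8 and C9 as in F2) | O=C[C@H](O[Si](CC)(CC)CC)[C@H](OC(=O)[C@H](CC/C=C/I)O[Si](c1ccccc1)(c1ccccc1)C(C)(C)C)CCC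
F5 | step 11 | (2S,5E,7R,8S,9R)-2-(tert-butyldiphenylsilyloxy)-7-hydroxy-9-propyl-8-(triethylsilyloxy)non-5-en-9-olide | CCC[C@H]1OC(=O)[C@@H](O[Si](c2ccccc2)(c2ccccc2)C(C)(C)C)CC/C=C/[C@@H](O)[C@@H]1O[Si](CC)(CC)CC
F6 | step 11 | (2S,5E,7R,8S,9R)-2-(tert-butyldiphenylsilyloxy)-7,8-dihydroxy-9-propylnon-5-en-9-olide | CCC[C@H]1OC(=O)[C@@H](O[Si](c2ccccc2)(c2ccccc2)C(C)(C)C)CC/C=C/[C@@H](O)[C@@H]1O
F7 | step 2 | 2,3-O-isopropylidene-D-ribo-pentodialdono-1,4-lactone | CC1(C)O[C@@H]2[C@@H](C=O)OC(=O)[C@@H]2O1
F8 | step 2 | (5Z)-5,6,7-trideoxy-2,3-O-isopropylidene-D-ribo-hept-5-enono-1,4-lactone | CC1(C)O[C@@H]2[C@@H](/C=C\C)OC(=O)[C@@H]2O1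
F9 | step 7 | 1-O-(tert-butyldimethylsilyl)-4-O-[(2S)-2-(tert-butyldiphenylsilyloxy)hex-5-ynoyl]-5,6,7-trideoxy-2,3-O-isopropylidene-D-ribo-heptitol | CC1(C)O[C@H]([C@@H](CCC)OC(=O)[C@H](CCC#C)O[Si](c2ccccc2)(c2ccccc2)C(C)(C)C)[C@H](CO[Si](C)(C)C(C)(C)C)O1
F10 | step 7 | (E)-alkenylzirconocene chloride of F9 (cyclopentadienyl ligands drawn sigma-bonded) | CC1(C)O[C@H]([C@@H](CCC)OC(=O)[C@H](CC/C=C/[Zr](Cl)(C2C=CC=C2)C2C=CC=C2)O[Si](c2ccccc2)(c2ccccc2)C(C)(C)C)[C@H](CO[Si](C)(C)C(C)(C)C)O1
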